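Numbering: cyclohexene ring C5–C10 (C5=C10, methyl C14 on C10, O-acyl on C6, lactone oxygen on C8), lactone carbons C11 and C12 with exocyclic methylene C13, side chain C4 (methyl C15)–C3–C2–C1–O on C5. The enabling feature is the α-methylene-γ-butyrolactone ring (O–C8–C7–C11(=C13)–C12=O) cis-fused to this cyclohexene: it equals an aldehyde (C8) plus the inner bond of a terminal allene (C7=C11=C13) plus CO (C12), and the Z alkene C5=C10 already holds C6 and C9 side by side.
Retrosynthesis: cut the two isobutyrate C–O bonds, then C7–C8, C11–C12 and C12–O(8) together, which opens both rings to an acyclic Z-allenyl aldehyde and CO. Further back: C11=C13 (alkyne plus formaldehyde), C6–C7 (acetylide on a lactone carbonyl), C5=C10 (aldol of (S)-citronellic acid with protected 4-hydroxybutan-2-one, then dehydration) and the tail alkene of citronellic acid (ozonolysis, gives C1–O).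
Forward: the chain is built first. A temporary dihydropyranone (O8–C8–C9–C10=C5–C6) fixes the Z geometry and is opened by the acetylide, and the alkyne is homologated to the allene. The cyclohexene and the lactone then close together in step 13, and the acyl groups go on last.
Stereochemistry: C4 comes from (S)-citronellic acid. C6 comes from a reagent-controlled oxazaborolidine reduction of an ynone. C7 and C8 are set in the key step, cis to each other through the metallacycle and anti to the C6 silyloxy group.

Key step: step 13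

Remark: (S)-citronellic acid is taken as the commercial chiral-pool material, and compounds 4–7 are carried as mixtures at C5 and C10 because both centres become sp2 in step 3. Abbreviations: TES = triethylsilyl, TBS = tert-butyldimethylsilyl, TBDPS = tert-butyldiphenylsilyl.

Step 1
Reactants: 1 4-hydroxybutan-2-one
Product: 2 4-(triethylsilyloxy)butan-2-one
Conditions: TESCl, imidazole, CH2Cl2, 0 °C → rt
Reagents that add atoms: chlorotriethylsilane, CC[Si](Cl)(CC)CC
Why: Imidazole-promoted silylation of a primary alcohol; the TES ether survives the enolate chemistry of step 2 and falls off in dilute acid.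

Step 2
Reactants: 3 (S)-citronellic acid; 2 4-(triethylsilyloxy)butan-2-one
Product: 6 4-hydroxy-4-methyl-3-[(2S)-6-methylhept-5-en-2-yl]oxan-2-one (hydroxy lactone), via silylated aldol acid 4 (not isolated), via dihydroxy acid 5 (not isolated)
Conditions: LiN(i-Pr)2 (2.2 equiv), THF, 0 °C → rt; 2, −78 °C; then 2 M aq. HCl, rt
Reagents that add atoms: none
Why: Aldol addition of a carboxylic acid dianion (lithium enediolate) to a ketone forms C5–C10, and acidification cleaves the TES ether and lets the 3,5-dihydroxy acid close to the δ-lactone; C4 is untouched and the mixture at C5 and C10 does not matter.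

Step 3
Reactants: 6 hydroxy lactone
Product: 8 4-methyl-3-[(2S)-6-methylhept-5-en-2-yl]-5,6-dihydro-2H-pyran-2-one, via tertiary mesylate 7 (not isolated)
Conditions: MsCl, Et3N, CH2Cl2, 0 °C; then DBU, rt
Reagents that add atoms: none
Why: Sulfonylation of the tertiary β-hydroxyl and base-induced E1cB elimination through the lactone enolate should give the conjugated tetrasubstituted alkene (DBU returns any β,γ-isomer to conjugation), and the ring forces C6 and C9 cis on C5=C10, so the Z geometry is fixed without a selective olefination.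

Step 4
Reactants: 8 dihydropyranone with the citronellyl tail
Product: 10 3-[(2S)-5-hydroxypentan-2-yl]-4-methyl-5,6-dihydro-2H-pyran-2-one, via aldehyde 9 (not isolated)
Conditions: O3, CH2Cl2/MeOH (4:1), −78 °C, to the first persistent blue; then NaBH4, −78 → 0 °C
Reagents that add atoms: ozone, [O-][O+]=O
Why: Ozonolysis with reductive borohydride work-up; ozone attacks the electron-rich trisubstituted alkene far faster than the electron-poor tetrasubstituted enoate, and NaBH4 at low temperature reduces the aldehyde but should leave the conjugated lactone.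

Step 5
Reactants: 10 hydroxy dihydropyranone
Product: 11 3-[(2S)-5-(tert-butyldiphenylsilyloxy)pentan-2-yl]-4-methyl-5,6-dihydro-2H-pyran-2-one
Conditions: TBDPSCl, imidazole, DMF, rt
Reagents that add atoms: tert-butyl(chloro)diphenylsilane, CC(C)(C)[Si](Cl)(c1ccccc1)c1ccccc1
Why: Standard silylation of a primary alcohol; the TBDPS ether is chosen because it outlasts the selective cleavage of a primary TBS ether in step 11.

Step 6
Reactants: 11 TBDPS-protected dihydropyranone; 12 ethynyltrimethylsilane
Product: 13 (4Z)-7-hydroxy-5-methyl-4-[(2S)-5-(tert-butyldiphenylsilyloxy)pentan-2-yl]-1-(trimethylsilyl)hept-4-en-1-yn-3-one (hydroxy ynone)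
Conditions: 12, n-BuLi, THF, −78 °C; then 11, −78 °C; sat. aq. NH4Cl
Reagents that add atoms: none
Why: 1,2-Addition of a lithium acetylide to a lactone carbonyl forms C6–C7 and stops at the lithium hemiketal at −78 °C, which opens to the hydroxy ynone on quench (the β,β-disubstituted enoate offers no conjugate pathway); the Z geometry is inherited from the ring.

Step 7
Reactants: 13 hydroxy ynone
Product: 14 (4Z)-7-(tert-butyldimethylsilyloxy)-5-methyl-4-[(2S)-5-(tert-butyldiphenylsilyloxy)pentan-2-yl]-1-(trimethylsilyl)hept-4-en-1-yn-3-one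
Conditions: TBSCl, imidazole, CH2Cl2, 0 °C → rt
Reagents that add atoms: tert-butyl(chloro)dimethylsilane, CC(C)(C)[Si](C)(C)Cl
Why: Imidazole-promoted silylation of the primary alcohol, which also draws any cyclic hemiketal form through the open chain.

Step 8
Reactants: 14 silyloxy ynone
Product: 16 (3S,4Z)-7-(tert-butyldimethylsilyloxy)-5-methyl-4-[(2S)-5-(tert-butyldiphenylsilyloxy)pentan-2-yl]hept-4-en-1-yn-3-ol, via silylalkynyl carbinol 15 (not isolated)
Conditions: (R)-Me-CBS oxazaborolidine (cat.), BH3·SMe2, THF, −30 °C; then MeOH, K2CO3, rt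
Reagents that add atoms: none
Why: Corey–Bakshi–Shibata reduction, in which the (R)-oxazaborolidine–borane complex treats the fully substituted alkenyl group as the large and the slim alkynyl group as the small substituent and delivers hydride to the face that gives the required C6 configuration (reagent control), after which methanolic carbonate cleaves the alkynyl C–Si bond.

Step 9
Reactants: 16 terminal propargylic alcohol; 17 paraformaldehyde
Product: 19 (4S,5Z)-8-(tert-butyldimethylsilyloxy)-6-methyl-5-[(2S)-5-(tert-butyldiphenylsilyloxy)pentan-2-yl]octa-1,2,5-trien-4-ol (allenol), via Mannich base 18 (not isolated)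
Conditions: (CH2O)n, CuI (0.5 equiv), Cy2NH, 1,4-dioxane, reflux
Reagents that add atoms: none
Why: Crabbé homologation: coupling of the terminal alkyne, formaldehyde and the amine, mediated by monovalent copper, gives the propargylic amine, which loses an imine by a copper-assisted 1,5-hydride shift to leave the terminal allene C7=C11=C13; the carbinol centre is not involved.

Step 10
Reactants: 19 allenol
Product: 20 (4S,5Z)-4,8-bis(tert-butyldimethylsilyloxy)-6-methyl-5-[(2S)-5-(tert-butyldiphenylsilyloxy)pentan-2-yl]octa-1,2,5-triene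
Conditions: TBSOTf, 2,6-lutidine, CH2Cl2, −78 °C
Reagents that add atoms: tert-butyldimethylsilyl trifluoromethanesulfonate, CC(C)(C)[Si](C)(C)OS(=O)(=O)C(F)(F)F
Why: Silyl triflate silylation of a hindered secondary alcohol with a non-nucleophilic base; only the O–H bond reacts, so C6 keeps its configuration.

Step 11
Reactants: 20 tris-silyl ether
Product: 21 (3Z,5S)-5-(tert-butyldimethylsilyloxy)-3-methyl-4-[(2S)-5-(tert-butyldiphenylsilyloxy)pentan-2-yl]octa-3,6,7-trien-1-ol
Conditions: HF·pyridine, pyridine, THF, 0 °C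
Reagents that add atoms: none
Why: Selective desilylation: buffered HF·pyridine cleaves the unhindered primary TBS ether at O8 much faster than the hindered secondary TBS ether at O6 or the TBDPS ether at O1.

Step 12
Reactants: 21 primary alcohol
Product: 22 (3Z,5S)-5-(tert-butyldimethylsilyloxy)-3-methyl-4-[(2S)-5-(tert-butyldiphenylsilyloxy)pentan-2-yl]octa-3,6,7-trienal (Z-allenyl aldehyde)
Conditions: Dess–Martin periodinane, NaHCO3, CH2Cl2, 0 °C → rt; filtered and used at once
Reagents that add atoms: none
Why: Dess–Martin oxidation under bicarbonate buffering is neutral and fast, so the β,γ-unsaturated aldehyde should not slip into conjugation.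

Step 13
Reactants: 22 Z-allenyl aldehyde; 23 carbon monoxide
Product: 24 (3aR,4S,7aR)-4-(tert-butyldimethylsilyloxy)-5-[(2S)-5-(tert-butyldiphenylsilyloxy)pentan-2-yl]-6-methyl-3-methylidene-3a,4,7,7a-tetrahydro-1-benzofuran-2(3H)-one
Conditions: Ru3(CO)12 (cat.), CO (20 atm), 1,4-dioxane, 120 °C
Reagents that add atoms: none
Why: Zerovalent ruthenium carbonyl binds the aldehyde C8=O and the proximal allene bond C7=C11 and couples them oxidatively to an oxaruthenacyclopentane (Ru–O–C8–C7–C11), which forms C7–C8; CO then inserts into the Ru–C11 alkenyl bond and C12–O reductive elimination releases the lactone and the catalyst. This is the known hetero-Pauson–Khand reaction of allenyl aldehydes, a [2+2+1] cyclocarbonylation that gives cis-fused α-methylene-γ-butyrolactones. The cyclohexene closes by 6-exo attack of C7 on the aldehyde carbon within the oxidative cyclisation, which is easy because the Z alkene C5=C10 already holds C6 and C9 on the same side; the five-membered lactone closes by acyl–oxygen reductive elimination from the six-membered acyl ruthenacycle. C7 and C8 should come out cis because both bonds are made on one face of the metallacycle; their sense relative to C6 is set by the C6 silyloxy group, which stands pseudoaxial to avoid allylic 1,2-strain with the C5 branch, so the metal-bound aldehyde oxygen avoids a 1,3-diaxial clash with it and the metallacycle forms on the opposite face, placing C11 trans to O6. The step needs reaction at the inner allene bond only, which the tether length secures (the distal C11=C13 bond stays as the exocyclic methylene), while the hindered tetrasubstituted C5=C10 alkene stays out and the neutral medium under CO pressure should keep the aldehyde from conjugating or losing CO.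

Step 14
Reactants: 24 bis-silyl lactone
Product: 25 (3aS,4S,7aR)-4-hydroxy-5-[(2S)-5-hydroxypentan-2-yl]-6-methyl-3-methylidene-3a,4,7,7a-tetrahydro-1-benzofuran-2(3H)-one (diol; same spatial arrangement as 24)
Conditions: HF·pyridine (excess), THF, 0 °C → rt
Reagents that add atoms: none
Why: Fluoride-induced desilylation of both silyl ethers; the acidic HF·pyridine medium spares the α-methylene lactone, which basic fluoride sources could attack by conjugate addition.

Step 15
Reactants: 25 diol
Product: 26 (4S)-4-[(3aR,4S,7aR)-6-methyl-3-methylidene-4-(2-methylpropanoyloxy)-2-oxo-2,3,3a,4,7,7a-hexahydro-1-benzofuran-5-yl]pentyl 2-methylpropanoate (target)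
Conditions: i-PrCOCl, pyridine, DMAP (cat.), CH2Cl2, 0 °C → rt
Reagents that add atoms: isobutyryl chloride, CC(C)C(Cl)=O
Why: DMAP-catalysed acylation of the primary and the allylic secondary alcohol with the acid chloride; no stereocentre is touched and the low temperature limits reversible amine addition to the methylene lactone.

Compound list
1 | 4-hydroxybutan-2-one | CC(=O)CCO | starting material
2 | 4-(triethylsilyloxy)butan-2-one | CC(=O)CCO[Si](CC)(CC)CC | intermediate
3 | (S)-citronellic acid, (3S)-3,7-dimethyloct-6-enoic acid | OC(=O)C[C@@H](C)CCC=C(C)C | starting material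
4 | 3-hydroxy-3-methyl-2-[(2S)-6-methylhept-5-en-2-yl]-5-(triethylsilyloxy)pentanoic acid (mixture at C5/C10) | OC(=O)C([C@@H](C)CCC=C(C)C)C(C)(O)CCO[Si](CC)(CC)CC | intermediate (not isolated)
5 | 3,5-dihydroxy-3-methyl-2-[(2S)-6-methylhept-5-en-2-yl]pentanoic acid (mixture at C5/C10) | OC(=O)C([C@@H](C)CCC=C(C)C)C(C)(O)CCO | intermediate (not isolated)
6 | 4-hydroxy-4-methyl-3-[(2S)-6-methylhept-5-en-2-yl]oxan-2-one (mixture at C5/C10) | O=C1OCCC(C)(O)C1[C@@H](C)CCC=C(C)C | intermediate
7 | 4-methyl-3-[(2S)-6-methylhept-5-en-2-yl]-2-oxooxan-4-yl methanesulfonate | O=C1OCCC(C)(OS(C)(=O)=O)C1[C@@H](C)CCC=C(C)C | intermediate (not isolated)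
8 | 4-methyl-3-[(2S)-6-methylhept-5-en-2-yl]-5,6-dihydro-2H-pyran-2-one | O=C1OCCC(C)=C1[C@@H](C)CCC=C(C)C | intermediate
9 | (4S)-4-(4-methyl-2-oxo-5,6-dihydro-2H-pyran-3-yl)pentanal | O=C1OCCC(C)=C1[C@@H](C)CCC=O | intermediate (not isolated)
10 | 3-[(2S)-5-hydroxypentan-2-yl]-4-methyl-5,6-dihydro-2H-pyran-2-one | O=C1OCCC(C)=C1[C@@H](C)CCCO | intermediate
11 | 3-[(2S)-5-(tert-butyldiphenylsilyloxy)pentan-2-yl]-4-methyl-5,6-dihydro-2H-pyran-2-one | O=C1OCCC(C)=C1[C@@H](C)CCCO[Si](c1ccccc1)(c1ccccc1)C(C)(C)C | intermediate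
12 | ethynyltrimethylsilane | C#C[Si](C)(C)C | starting material
13 | (4Z)-7-hydroxy-5-methyl-4-[(2S)-5-(tert-butyldiphenylsilyloxy)pentan-2-yl]-1-(trimethylsilyl)hept-4-en-1-yn-3-one | OCC/C(C)=C([C@@H](C)CCCO[Si](c1ccccc1)(c1ccccc1)C(C)(C)C)\C(=O)C#C[Si](C)(C)C | intermediate
14 | (4Z)-7-(tert-butyldimethylsilyloxy)-5-methyl-4-[(2S)-5-(tert-butyldiphenylsilyloxy)pentan-2-yl]-1-(trimethylsilyl)hept-4-en-1-yn-3-one | CC(C)(C)[Si](C)(C)OCC/C(C)=C([C@@H](C)CCCO[Si](c1ccccc1)(c1ccccc1)C(C)(C)C)\C(=O)C#C[Si](C)(C)C | intermediate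
15 | (3R,4Z)-7-(tert-butyldimethylsilyloxy)-5-methyl-4-[(2S)-5-(tert-butyldiphenylsilyloxy)pentan-2-yl]-1-(trimethylsilyl)hept-4-en-1-yn-3-ol | CC(C)(C)[Si](C)(C)OCC/C(C)=C([C@@H](C)CCCO[Si](c1ccccc1)(c1ccccc1)C(C)(C)C)\[C@@H](O)C#C[Si](C)(C)C | intermediate (not isolated)
16 | (3S,4Z)-7-(tert-butyldimethylsilyloxy)-5-methyl-4-[(2S)-5-(tert-butyldiphenylsilyloxy)pentan-2-yl]hept-4-en-1-yn-3-ol | CC(C)(C)[Si](C)(C)OCC/C(C)=C([C@@H](C)CCCO[Si](c1ccccc1)(c1ccccc1)C(C)(C)C)\[C@@H](O)C#C | intermediate
17 | paraformaldehyde (source of formaldehyde) | C=O | starting material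
18 | (4S,5Z)-8-(tert-butyldimethylsilyloxy)-1-(dicyclohexylamino)-6-methyl-5-[(2S)-5-(tert-butyldiphenylsilyloxy)pentan-2-yl]oct-5-en-2-yn-4-ol | CC(C)(C)[Si](C)(C)OCC/C(C)=C([C@@H](C)CCCO[Si](c1ccccc1)(c1ccccc1)C(C)(C)C)\[C@@H](O)C#CCN(C1CCCCC1)C1CCCCC1 | intermediate (not isolated)
19 | (4S,5Z)-8-(tert-butyldimethylsilyloxy)-6-methyl-5-[(2S)-5-(tert-butyldiphenylsilyloxy)pentan-2-yl]octa-1,2,5-trien-4-ol | CC(C)(C)[Si](C)(C)OCC/C(C)=C([C@@H](C)CCCO[Si](c1ccccc1)(c1ccccc1)C(C)(C)C)\[C@@H](O)C=C=C | intermediate
20 | (4S,5Z)-4,8-bis(tert-butyldimethylsilyloxy)-6-methyl-5-[(2S)-5-(tert-butyldiphenylsilyloxy)pentan-2-yl]octa-1,2,5-triene | CC(C)(C)[Si](C)(C)OCC/C(C)=C([C@@H](C)CCCO[Si](c1ccccc1)(c1ccccc1)C(C)(C)C)\[C@@H](O[Si](C)(C)C(C)(C)C)C=C=C | intermediate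
21 | (3Z,5S)-5-(tert-butyldimethylsilyloxy)-3-methyl-4-[(2S)-5-(tert-butyldiphenylsilyloxy)pentan-2-yl]octa-3,6,7-trien-1-ol | OCC/C(C)=C([C@@H](C)CCCO[Si](c1ccccc1)(c1ccccc1)C(C)(C)C)\[C@@H](O[Si](C)(C)C(C)(C)C)C=C=C | intermediate
22 | (3Z,5S)-5-(tert-butyldimethylsilyloxy)-3-methyl-4-[(2S)-5-(tert-butyldiphenylsilyloxy)pentan-2-yl]octa-3,6,7-trienal | O=CC/C(C)=C([C@@H](C)CCCO[Si](c1ccccc1)(c1ccccc1)C(C)(C)C)\[C@@H](O[Si](C)(C)C(C)(C)C)C=C=C | intermediate
23 | carbon monoxide | [C-]#[O+] | starting material
24 | (3aR,4S,7aR)-4-(tert-butyldimethylsilyloxy)-5-[(2S)-5-(tert-butyldiphenylsilyloxy)pentan-2-yl]-6-methyl-3-methylidene-3a,4,7,7a-tetrahydro-1-benzofuran-2(3H)-one | C=C1C(=O)O[C@@H]2CC(C)=C([C@@H](C)CCCO[Si](c3ccccc3)(c3ccccc3)C(C)(C)C)[C@@H](O[Si](C)(C)C(C)(C)C)[C@H]12 | intermediate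
25 | (3aS,4S,7aR)-4-hydroxy-5-[(2S)-5-hydroxypentan-2-yl]-6-methyl-3-methylidene-3a,4,7,7a-tetrahydro-1-benzofuran-2(3H)-one | C=C1C(=O)O[C@@H]2CC(C)=C([C@@H](C)CCCO)[C@@H](O)[C@H]12 | intermediate
26 | (4S)-4-[(3aR,4S,7aR)-6-methyl-3-methylidene-4-(2-methylpropanoyloxy)-2-oxo-2,3,3a,4,7,7a-hexahydro-1-benzofuran-5-yl]pentyl 2-methylpropanoate | C=C1C(=O)O[C@@H]2CC(C)=C([C@@H](C)CCCOC(=O)C(C)C)[C@@H](OC(=O)C(C)C)[C@H]12 | target

Total step count: 15.
Longest linear sequence: 15 steps (1 → 26 through steps 1–15); 14 steps from (S)-citronellic acid 3.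

Steps most likely to fail

Step 13. The aldehyde may conjugate or lose CO at 120 °C before it is captured in the metallacycle, and face selection relative to C6 may be incomplete. The fallback sets out from aldehyde 22 and makes the same bonds in stages at low temperature. Distannylation of the allene catalysed by zerovalent palladium ([PdCl(C3H5)]2, Bu3SnSnBu3, THF, rt) generates a 2-stannylallyl stannane that adds to the aldehyde in the flask and should give the cis stannylvinyl cyclohexenol F1 (C7–C8 formed). Iododestannylation (I2, CH2Cl2, 0 °C) gives the iodovinyl cyclohexenol F2. Carbonylative lactonisation (Pd(PPh3)4, CO 1 atm, Et3N, MeCN, 60 °C) then forms C11–C12 and C12–O and comes back to the route at 24.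

Step 6. The acetylide may deprotonate the γ-positions of the unsaturated lactone instead of adding, or the adduct may persist as a cyclic hemiketal that silylates sluggishly in step 7. The fallback sets out from lactone 11. Aminolysis with Me(MeO)NH·HCl and AlMe3 (CH2Cl2, 0 °C) opens the ring to the hydroxy Weinreb amide F3, and immediate silylation (TBSCl, imidazole) gives the silyloxy Weinreb amide F4. Lithium (trimethylsilyl)acetylide (THF, −78 → 0 °C) then adds once through the chelated tetrahedral intermediate and returns to the route at ynone 14.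

Step 8. Facial selectivity in the hydride delivery may be poor if the catalyst does not tell the alkenyl flank from the silylalkynyl flank, or if the C4 centre works against it. The fallback sets out from ynone 14 and replaces catalyst control by separation and recycling. Luche reduction (NaBH4, CeCl3·7H2O, MeOH, −78 °C) gives both C6 epimers, which are diastereomers because C4 is fixed and should be separable by chromatography. The unwanted epimeric carbinol F5 is oxidised back to 14 (MnO2, CH2Cl2) and resubmitted. The wanted epimer rejoins the route at 15, which is desilylated at carbon (K2CO3, MeOH) to 16.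

Further compounds
F1 | step 13 | (1R,5S,6R)-5-(tert-butyldimethylsilyloxy)-4-[(2S)-5-(tert-butyldiphenylsilyloxy)pentan-2-yl]-3-methyl-6-[1-(tributylstannyl)ethenyl]cyclohex-3-en-1-ol (configuration at C6, C7, C8 as in 24) | O[C@@H]1CC(C)=C([C@@H](C)CCCO[Si](c2ccccc2)(c2ccccc2)C(C)(C)C)[C@@H](O[Si](C)(C)C(C)(C)C)[C@@H]1C(=C)[Sn](CCCC)(CCCC)CCCC
F2 | step 13 | (1R,5S,6R)-5-(tert-butyldimethylsilyloxy)-4-[(2S)-5-(tert-butyldiphenylsilyloxy)pentan-2-yl]-6-(1-iodoethenyl)-3-methylcyclohex-3-en-1-ol | O[C@@H]1CC(C)=C([C@@H](C)CCCO[Si](c2ccccc2)(c2ccccc2)C(C)(C)C)[C@@H](O[Si](C)(C)C(C)(C)C)[C@@H]1C(I)=C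
F3 | step 6 | (2Z)-5-hydroxy-N-methoxy-N,3-dimethyl-2-[(2S)-5-(tert-butyldiphenylsilyloxy)pentan-2-yl]pent-2-enamide | OCC/C(C)=C([C@@H](C)CCCO[Si](c1ccccc1)(c1ccccc1)C(C)(C)C)\C(=O)N(C)OC
F4 | step 6 | (2Z)-5-(tert-butyldimethylsilyloxy)-N-methoxy-N,3-dimethyl-2-[(2S)-5-(tert-butyldiphenylsilyloxy)pentan-2-yl]pent-2-enamide | CC(C)(C)[Si](C)(C)OCC/C(C)=C([C@@H](C)CCCO[Si](c1ccccc1)(c1ccccc1)C(C)(C)C)\C(=O)N(C)OC
F5 | step 8 | (3S,4Z)-7-(tert-butyldimethylsilyloxy)-5-methyl-4-[(2S)-5-(tert-butyldiphenylsilyloxy)pentan-2-yl]-1-(trimethylsilyl)hept-4-en-1-yn-3-ol (C6 epimer of 15) | CC(C)(C)[Si](C)(C)OCC/C(C)=C([C@@H](C)CCCO[Si](c1ccccc1)(c1ccccc1)C(C)(C)C)\[C@H](O)C#C[Si](C)(C)C
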